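**Retrosynthetic overview**
1. Target 38 ⇐ C3 desilylation, C8 isobutyrylation and Mannich/elimination α-methylenation of the 13-nor lactone 32.
2. Ten-membered carbocycle of 32 ⇐ ring-closing metathesis at C4=C5 (Z) of the vinyl/isopropenyl diene 31; oxirane ⇐ Shi epoxidation of the E C1=C10 olefin; γ-lactone ⇐ oxidative lactonisation of the C6/C12 diol 27.
3. C1–C4 ⇐ Negishi carboalumination of alkyne 19 and opening of ethylene oxide, then isopropenyl addition, oxidation and CBS reduction (C3).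
4. C5–C9 core 19 ⇐ Noyori transfer hydrogenation of an ynone (C6), Fráter–Seebach allylation (C7) and ketoreductase reduction of β-keto ester 3 (C8, first stereocentre), made from achiral 1 and 2.
5. Ring order: γ-lactone (step 20), oxirane (step 22), ten-membered ring (step 23).

Assumption: locants C1–C15 are those of the germacrane skeleton of the target (C12 lactone carbonyl, C13 exocyclic CH2, C14 epoxide methyl, C15 olefinic methyl), and an (S)-selective ketoreductase from a commercial screening panel is taken to accept keto ester 3.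

**Route**

Step 1
Reactants: 1 ethyl 4-chloro-3-oxobutanoate; 2 4-methoxybenzyl alcohol
Product: 3 ethyl 4-[(4-methoxybenzyl)oxy]-3-oxobutanoate
Conditions: NaH (2.2 equiv), THF, 0 °C → rt; aq. citric acid work-up
Reagents that add atoms: none
Why: Williamson ether synthesis in which one equivalent of NaH stores the keto ester as its enolate while the sodium alkoxide of 2 displaces the primary chloride by SN2, and no stereocentre is formed.

Step 2
Reactants: 3 keto ester
Product: 4 ethyl (3S)-3-hydroxy-4-[(4-methoxybenzyl)oxy]butanoate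
Conditions: ketoreductase ((S)-selective, NADPH-dependent), NADP+ (cat.), i-PrOH (10% v/v), phosphate buffer pH 7.0, 30 °C
Reagents that add atoms: none
Why: Biocatalytic asymmetric ketone reduction by a ketoreductase (alcohol dehydrogenase class), for which β-keto esters are standard substrates, delivers the NADPH hydride to one face of the C8 carbonyl to give the (S)-carbinol in >99% ee while isopropanol recycles the cofactor.

Step 3
Reactants: 4 (S)-hydroxy ester
Product: 5 ethyl (2R,3S)-3-hydroxy-4-[(4-methoxybenzyl)oxy]-2-(prop-2-en-1-yl)butanoate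
Conditions: LiN(i-Pr)2 (2.2 equiv), THF, −78 → −20 °C; allyl bromide, DMPU, −78 → −15 °C
Reagents that add atoms: allyl bromide C=CCBr
Why: Fráter–Seebach alkylation, in which the chelated lithium alkoxide–enolate dianion is allylated on the face of the chelate ring opposite the C9 substituent, sets C7 anti to the C8 hydroxyl (usually ≥95:5).

Step 4
Reactants: 5 anti-allyl hydroxy ester
Product: 6 ethyl (2R)-2-[(4S)-2-(4-methoxyphenyl)-1,3-dioxolan-4-yl]pent-4-enoate
Conditions: DDQ (1.2 equiv), 4 Å molecular sieves, CH2Cl2 (anhydrous), 0 °C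
Reagents that add atoms: none
Why: Oxidative acetal formation (Oikawa–Yonemitsu), in which DDQ oxidises the PMB ether to an oxocarbenium ion that the neighbouring C8 hydroxyl traps, masks O8 and O9 together without touching C7 or C8 (the new acetal carbon is an inconsequential epimer mixture).

Step 5
Reactants: 6 acetal ester
Product: 9 (3R)-3-[(4S)-2-(4-methoxyphenyl)-1,3-dioxolan-4-yl]oxolan-2-one, via aldehyde 7 (not isolated), via hydroxy ester 8 (not isolated)
Conditions: OsO4 (2 mol %), NaIO4 (4 equiv), 2,6-lutidine, dioxane/H2O, rt; then NaBH4, MeOH, 0 °C; crude warmed in PhMe, 50 °C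
Reagents that add atoms: osmium tetroxide O=[Os](=O)(=O)=O; sodium periodate [Na+].[O-]I(=O)(=O)=O
Why: Lemieux–Johnson oxidative cleavage of the terminal olefin, chemoselective borohydride reduction of the aldehyde and lactonisation of the γ-hydroxy ester turn the allyl group into C11–C12 and distinguish the C6 acyl carbon from C12 without base that could epimerise C7.

Step 6
Reactants: 9 lactone
Product: 10 (4R)-6-hydroxy-4-[(4S)-2-(4-methoxyphenyl)-1,3-dioxolan-4-yl]-1-(trimethylsilyl)hex-1-yn-3-one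
Conditions: LiC≡CSiMe3 (1.3 equiv), THF, −78 °C; aq. NH4Cl quench at −78 °C
Reagents that add atoms: lithium (trimethylsilyl)acetylide [Li]C#C[Si](C)(C)C
Why: Nucleophilic acyl addition of an alkynyllithium to a lactone stops after one addition because the tetrahedral lithium hemiketal is stable at −78 °C, and the cold quench releases the ynone with C7 intact.

Step 7
Reactants: 10 hydroxy ynone
Product: 11 O12-triethylsilyl ynone
Conditions: Et3SiCl, imidazole, CH2Cl2, 0 °C
Reagents that add atoms: chlorotriethylsilane CC[Si](Cl)(CC)CC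
Why: Silyl ether formation at the primary hydroxyl locks the open-chain ynone form and protects O12.

Step 8
Reactants: 11 silylated ynone
Product: 12 (3S,4S)-propargylic alcohol
Conditions: Ru[(S,S)-TsNCH(Ph)CH(Ph)NH](p-cymene) (3 mol %), i-PrOH, rt
Reagents that add atoms: none
Why: Noyori asymmetric transfer hydrogenation with the (S,S)-configured ruthenium hydride reduces the alkynyl ketone under reagent control to the (S)-propargylic alcohol, which sets C6 (typically >95:5) under base-free conditions that leave C7 untouched.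

Step 9
Reactants: 12 propargylic alcohol
Product: 14 (3R,4S)-allylic alcohol with the C5 vinyl group, via terminal alkyne 13 (not isolated)
Conditions: K2CO3, MeOH, rt; then AcOH to neutral, H2 (1 atm), Pd/CaCO3 poisoned with Pb(OAc)2 (Lindlar catalyst), quinoline, rt
Reagents that add atoms: none
Why: Methanolysis of the alkynylsilane (protodesilylation) followed by Lindlar semihydrogenation stops at the vinyl group because the poisoned palladium surface does not reduce olefins, benzylidene acetals or silyl ethers.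

Step 10
Reactants: 14 allylic alcohol
Product: 15 bis(triethylsilyl) ether
Conditions: Et3SiOTf, 2,6-lutidine, CH2Cl2, −78 °C
Reagents that add atoms: triethylsilyl trifluoromethanesulfonate CC[Si](CC)(CC)OS(=O)(=O)C(F)(F)F
Why: Silyl ether formation with the silyl triflate is reactive enough for the hindered secondary allylic alcohol at low temperature.

Step 11
Reactants: 15 acetal bis-silyl ether
Product: 16 (2S,3R,4R)-primary alcohol with the PMB ether on O8
Conditions: i-Bu2AlH (4 equiv), CH2Cl2, −78 → 0 °C; aq. potassium sodium tartrate work-up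
Reagents that add atoms: none
Why: Regioselective reductive cleavage of the 4-methoxybenzylidene acetal occurs because aluminium coordinates the less hindered primary oxygen O9 and hydride reduces the resulting oxocarbenium ion, so the PMB ether ends on the secondary O8 and the C9 hydroxyl is freed.

Step 12
Reactants: 16 primary alcohol
Product: 18 (3R,4R,5R)-silylated enyne, via triflate 17 (not isolated)
Conditions: Tf2O, 2,6-lutidine, CH2Cl2, −78 °C; then LiC≡CSiMe3, THF/DMPU, −78 → −20 °C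
Reagents that add atoms: lithium (trimethylsilyl)acetylide [Li]C#C[Si](C)(C)C
Why: Triflate formation and SN2 alkylation of a lithium acetylide displace the primary triflate at low temperature faster than elimination, forging C9–C10 with C8 unchanged.

Step 13
Reactants: 18 alkynylsilane
Product: 19 (3R,4R,5R)-terminal alkyne
Conditions: K2CO3, MeOH, rt
Reagents that add atoms: none
Why: Protodesilylation of the alkynylsilane by methoxide proceeds under conditions to which triethylsilyl ethers are stable.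

Step 14
Reactants: 19 terminal alkyne
Product: 22 (3E,6R,7R,8R)-homoallylic alcohol, via alkenylalane 20 (not isolated), via lithium alanate 21 (not isolated)
Conditions: Me3Al (3 equiv), Cp2ZrCl2 (25 mol %), CH2Cl2, 0 °C → rt; volatiles removed; n-BuLi (1 equiv), THF/hexane, −78 °C; ethylene oxide, −78 → 0 °C
Reagents that add atoms: trimethylaluminium C[Al](C)C; ethylene oxide C1CO1
Why: Negishi zirconium-catalysed carboalumination (syn addition of methyl and aluminium with methyl on the internal carbon) fixes the E-trisubstituted C1=C10 olefin, and the lithium alkenylalanate opens ethylene oxide with retention of olefin geometry to add C2 and C3.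

Step 15
Reactants: 22 homoallylic alcohol
Product: 23 β,γ-unsaturated aldehyde
Conditions: Dess–Martin periodinane, NaHCO3, CH2Cl2, 0 °C
Reagents that add atoms: none
Why: Dess–Martin oxidation under buffered non-basic conditions gives the β,γ-unsaturated aldehyde without migration of the olefin into conjugation.

Step 16
Reactants: 23 aldehyde
Product: 24 isopropenyl carbinol (both C3 epimers)
Conditions: CH2=C(CH3)MgBr (1.3 equiv), THF, −78 °C; aq. NH4Cl
Reagents that add atoms: isopropenylmagnesium bromide C=C(C)[Mg]Br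
Why: Grignard 1,2-addition at −78 °C installs C4 and C15, with no attempt to control C3 because both epimers converge in the next step.

Step 17
Reactants: 24 epimeric alcohols
Product: 25 isopropenyl ketone
Conditions: Dess–Martin periodinane, NaHCO3, CH2Cl2, 0 °C
Reagents that add atoms: none
Why: Dess–Martin oxidation converts both C3 epimers into a single enone under neutral conditions that keep the skipped olefin in place.

Step 18
Reactants: 25 enone
Product: 26 (3S)-allylic alcohol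
Conditions: (R)-2-methyl-CBS-oxazaborolidine (30 mol %), catecholborane, PhMe, −78 °C
Reagents that add atoms: none
Why: Corey–Bakshi–Shibata reduction, in which the (R)-oxazaborolidine binds the ketone with the α-branched isopropenyl group as the large substituent and catecholborane (inert to the olefins at −78 °C) delivers hydride, gives the (3S)-alcohol under reagent control.

Step 19
Reactants: 26 bis-silyl ether
Product: 27 triol
Conditions: PPTS, MeOH/CH2Cl2, 0 °C → rt
Reagents that add atoms: none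
Why: Acid-catalysed methanolysis of the two triethylsilyl ethers is mild enough to spare the PMB ether and both allylic alcohols.

Step 20
Reactants: 27 triol
Product: 29 (4R,5R)-hydroxy lactone, via lactol 28 (not isolated)
Conditions: TEMPO (20 mol %), PhI(OAc)2 (2.5 equiv), CH2Cl2, rt
Reagents that add atoms: none
Why: TEMPO/PhI(OAc)2 oxidative lactonisation oxidises only the primary C12 alcohol, the aldehyde is captured by the C6 hydroxyl as a lactol and this is oxidised to the γ-lactone, whose trans ring substituents follow from the already fixed C6 and C7 centres.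

Step 21
Reactants: 29 hydroxy lactone
Product: 30 C3 triethylsilyl ether
Conditions: Et3SiCl, imidazole, DMAP (cat.), CH2Cl2, 0 °C → rt
Reagents that add atoms: chlorotriethylsilane CC[Si](Cl)(CC)CC
Why: Silyl ether formation at the only free hydroxyl gives a C3 protecting group that can be removed last under very mild conditions.

Step 22
Reactants: 30 triene lactone
Product: 31 (1S,10S)-epoxy lactone
Conditions: ent-Shi ketone (L-fructose-derived, 30 mol %), Oxone (2KHSO5·KHSO4·K2SO4), K2CO3, Bu4NHSO4, MeCN/CH2(OMe)2/aq. Na2B4O7 buffer, 0 °C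
Reagents that add atoms: potassium peroxymonosulfate [K+].[O-]S(=O)(=O)OO
Why: Shi asymmetric epoxidation, in which the dioxirane of the L-fructose-derived ketone transfers oxygen to the electron-rich E-trisubstituted C1=C10 olefin through a spiro transition state, gives the (1S,10S)-epoxide under reagent control while the 1,1-disubstituted and monosubstituted olefins react much more slowly.

Step 23
Reactants: 31 epoxy diene lactone
Product: 32 ten-membered 13-nor lactone with the Z C4=C5 olefin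
Conditions: second-generation Grubbs catalyst (H2IMes)(PCy3)Cl2Ru=CHPh (2 × 10 mol %), 1,4-benzoquinone (20 mol %), PhMe (1 mM), 80 °C
Reagents that add atoms: none
Why: Ring-closing olefin metathesis, in which the ruthenium alkylidene loads at the vinyl group and closes onto the isopropenyl group with loss of ethylene, gives a ten-membered ring that can hold the new trisubstituted olefin only in the ring-cis (Z) geometry that the target needs.

Step 24
Reactants: 32 macrocyclic lactone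
Product: 35 α-methylene lactone, via Mannich base 33 (not isolated), via methiodide 34 (not isolated)
Conditions: LiN(i-Pr)2 (1.3 equiv), THF, −78 °C; CH2=NMe2+ I− (3 equiv), −78 °C → rt; then MeI, MeOH/CH2Cl2, rt; then NaHCO3 (aq.), EtOAc, rt
Reagents that add atoms: Eschenmoser's salt (N,N-dimethylmethyleneiminium iodide) C=[N+](C)C.[I-]
Why: Mannich reaction of the lactone lithium enolate with Eschenmoser's salt followed by N-methylation and Hofmann-type elimination gives the exocyclic methylene, the transient C11 centre being destroyed in the elimination.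

Step 25
Reactants: 35 PMB ether
Product: 36 C8 alcohol
Conditions: DDQ (1.5 equiv), CH2Cl2/pH 7 phosphate buffer (10:1), 0 °C
Reagents that add atoms: none
Why: Oxidative cleavage of the PMB ether with DDQ (hydride abstraction then hydrolysis of the oxocarbenium ion) at neutral pH forms no C8 alkoxide able to translactonise and spares the epoxide.

Step 26
Reactants: 36 C8 alcohol
Product: 37 C8 isobutyrate
Conditions: (i-PrCO)2O, DMAP, Et3N, CH2Cl2, 0 °C → rt
Reagents that add atoms: isobutyric anhydride CC(C)C(=O)OC(=O)C(C)C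
Why: DMAP-catalysed acylation (nucleophilic catalysis via the acylpyridinium ion) of the only free hydroxyl installs the isobutyrate.

Step 27
Reactants: 37 C3 triethylsilyl ether
Product: 38 target CNP0261225.3
Conditions: HF·pyridine, pyridine, THF, 0 °C
Reagents that add atoms: none
Why: Fluoride-mediated desilylation cleaves the allylic triethylsilyl ether within minutes in pyridine-buffered HF·pyridine at 0 °C, conditions that leave the epoxide, the isobutyrate and the α-methylene lactone untouched.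

**Compound list**

1 | ethyl 4-chloro-3-oxobutanoate | CCOC(=O)CC(=O)CCl | starting material
2 | (4-methoxyphenyl)methanol (4-methoxybenzyl alcohol) | COc1ccc(CO)cc1 | starting material
3 | ethyl 4-[(4-methoxybenzyl)oxy]-3-oxobutanoate | CCOC(=O)CC(=O)COCc1ccc(OC)cc1 | intermediate
4 | ethyl (3S)-3-hydroxy-4-[(4-methoxybenzyl)oxy]butanoate | CCOC(=O)C[C@H](O)COCc1ccc(OC)cc1 | intermediate
5 | ethyl (2R,3S)-3-hydroxy-4-[(4-methoxybenzyl)oxy]-2-(prop-2-en-1-yl)butanoate | CCOC(=O)[C@H](CC=C)[C@H](O)COCc1ccc(OC)cc1 | intermediate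
6 | ethyl (2R)-2-[(4S)-2-(4-methoxyphenyl)-1,3-dioxolan-4-yl]pent-4-enoate (both epimers at the acetal carbon, as in 7–15) | CCOC(=O)[C@H](CC=C)[C@H]1COC(c2ccc(OC)cc2)O1 | intermediate
7 | ethyl (2R)-2-[(4S)-2-(4-methoxyphenyl)-1,3-dioxolan-4-yl]-4-oxobutanoate | CCOC(=O)[C@H](CC=O)[C@H]1COC(c2ccc(OC)cc2)O1 | intermediate
8 | ethyl (2R)-4-hydroxy-2-[(4S)-2-(4-methoxyphenyl)-1,3-dioxolan-4-yl]butanoate | CCOC(=O)[C@H](CCO)[C@H]1COC(c2ccc(OC)cc2)O1 | intermediate
9 | (3R)-3-[(4S)-2-(4-methoxyphenyl)-1,3-dioxolan-4-yl]oxolan-2-one | O=C1OCC[C@@H]1[C@H]2COC(c3ccc(OC)cc3)O2 | intermediate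
10 | (4R)-6-hydroxy-4-[(4S)-2-(4-methoxyphenyl)-1,3-dioxolan-4-yl]-1-(trimethylsilyl)hex-1-yn-3-one | C[Si](C)(C)C#CC(=O)[C@H](CCO)[C@H]1COC(c2ccc(OC)cc2)O1 | intermediate
11 | (4R)-4-[(4S)-2-(4-methoxyphenyl)-1,3-dioxolan-4-yl]-6-[(triethylsilyl)oxy]-1-(trimethylsilyl)hex-1-yn-3-one | C[Si](C)(C)C#CC(=O)[C@H](CCO[Si](CC)(CC)CC)[C@H]1COC(c2ccc(OC)cc2)O1 | intermediate
12 | (3S,4S)-4-[(4S)-2-(4-methoxyphenyl)-1,3-dioxolan-4-yl]-6-[(triethylsilyl)oxy]-1-(trimethylsilyl)hex-1-yn-3-ol | C[Si](C)(C)C#C[C@@H](O)[C@H](CCO[Si](CC)(CC)CC)[C@H]1COC(c2ccc(OC)cc2)O1 | intermediate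
13 | (3S,4S)-4-[(4S)-2-(4-methoxyphenyl)-1,3-dioxolan-4-yl]-6-[(triethylsilyl)oxy]hex-1-yn-3-ol | C#C[C@@H](O)[C@H](CCO[Si](CC)(CC)CC)[C@H]1COC(c2ccc(OC)cc2)O1 | intermediate
14 | (3R,4S)-4-[(4S)-2-(4-methoxyphenyl)-1,3-dioxolan-4-yl]-6-[(triethylsilyl)oxy]hex-1-en-3-ol | C=C[C@@H](O)[C@H](CCO[Si](CC)(CC)CC)[C@H]1COC(c2ccc(OC)cc2)O1 | intermediate
15 | (3R,4R)-4-[(4S)-2-(4-methoxyphenyl)-1,3-dioxolan-4-yl]-3,6-bis[(triethylsilyl)oxy]hex-1-ene | C=C[C@@H](O[Si](CC)(CC)CC)[C@H](CCO[Si](CC)(CC)CC)[C@H]1COC(c2ccc(OC)cc2)O1 | intermediate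
16 | (2S,3R,4R)-2-[(4-methoxybenzyl)oxy]-4-[(triethylsilyl)oxy]-3-{2-[(triethylsilyl)oxy]ethyl}hex-5-en-1-ol | C=C[C@@H](O[Si](CC)(CC)CC)[C@H](CCO[Si](CC)(CC)CC)[C@H](OCc1ccc(OC)cc1)CO | intermediate
17 | (2S,3R,4R)-2-[(4-methoxybenzyl)oxy]-4-[(triethylsilyl)oxy]-3-{2-[(triethylsilyl)oxy]ethyl}hex-5-en-1-yl trifluoromethanesulfonate | C=C[C@@H](O[Si](CC)(CC)CC)[C@H](CCO[Si](CC)(CC)CC)[C@H](OCc1ccc(OC)cc1)COS(=O)(=O)C(F)(F)F | intermediate
18 | (3R,4R,5R)-5-[(4-methoxybenzyl)oxy]-3-[(triethylsilyl)oxy]-4-{2-[(triethylsilyl)oxy]ethyl}-8-(trimethylsilyl)oct-1-en-7-yne | C=C[C@@H](O[Si](CC)(CC)CC)[C@H](CCO[Si](CC)(CC)CC)[C@H](OCc1ccc(OC)cc1)CC#C[Si](C)(C)C | intermediate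
19 | (3R,4R,5R)-5-[(4-methoxybenzyl)oxy]-3-[(triethylsilyl)oxy]-4-{2-[(triethylsilyl)oxy]ethyl}oct-1-en-7-yne | C=C[C@@H](O[Si](CC)(CC)CC)[C@H](CCO[Si](CC)(CC)CC)[C@H](OCc1ccc(OC)cc1)CC#C | intermediate
20 | dimethyl[(1E,4R,5R,6R)-4-[(4-methoxybenzyl)oxy]-2-methyl-6-[(triethylsilyl)oxy]-5-{2-[(triethylsilyl)oxy]ethyl}octa-1,7-dien-1-yl]alane | C=C[C@@H](O[Si](CC)(CC)CC)[C@H](CCO[Si](CC)(CC)CC)[C@H](OCc1ccc(OC)cc1)C/C(C)=C/[Al](C)C | intermediate
21 | lithium butyl(dimethyl)[(1E,4R,5R,6R)-4-[(4-methoxybenzyl)oxy]-2-methyl-6-[(triethylsilyl)oxy]-5-{2-[(triethylsilyl)oxy]ethyl}octa-1,7-dien-1-yl]aluminate | C=C[C@@H](O[Si](CC)(CC)CC)[C@H](CCO[Si](CC)(CC)CC)[C@H](OCc1ccc(OC)cc1)C/C(C)=C/[Al-](C)(C)CCCC.[Li+] | intermediate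
22 | (3E,6R,7R,8R)-6-[(4-methoxybenzyl)oxy]-4-methyl-8-[(triethylsilyl)oxy]-7-{2-[(triethylsilyl)oxy]ethyl}deca-3,9-dien-1-ol | C=C[C@@H](O[Si](CC)(CC)CC)[C@H](CCO[Si](CC)(CC)CC)[C@H](OCc1ccc(OC)cc1)C/C(C)=C/CCO | intermediate
23 | (3E,6R,7R,8R)-6-[(4-methoxybenzyl)oxy]-4-methyl-8-[(triethylsilyl)oxy]-7-{2-[(triethylsilyl)oxy]ethyl}deca-3,9-dienal | C=C[C@@H](O[Si](CC)(CC)CC)[C@H](CCO[Si](CC)(CC)CC)[C@H](OCc1ccc(OC)cc1)C/C(C)=C/CC=O | intermediate
24 | (5E,8R,9R,10R)-8-[(4-methoxybenzyl)oxy]-2,6-dimethyl-10-[(triethylsilyl)oxy]-9-{2-[(triethylsilyl)oxy]ethyl}dodeca-1,5,11-trien-3-ol (both C3 epimers) | C=C[C@@H](O[Si](CC)(CC)CC)[C@H](CCO[Si](CC)(CC)CC)[C@H](OCc1ccc(OC)cc1)C/C(C)=C/CC(O)C(C)=C | intermediate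
25 | (5E,8R,9R,10R)-8-[(4-methoxybenzyl)oxy]-2,6-dimethyl-10-[(triethylsilyl)oxy]-9-{2-[(triethylsilyl)oxy]ethyl}dodeca-1,5,11-trien-3-one | C=C[C@@H](O[Si](CC)(CC)CC)[C@H](CCO[Si](CC)(CC)CC)[C@H](OCc1ccc(OC)cc1)C/C(C)=C/CC(=O)C(C)=C | intermediate
26 | (3S,5E,8R,9R,10R)-8-[(4-methoxybenzyl)oxy]-2,6-dimethyl-10-[(triethylsilyl)oxy]-9-{2-[(triethylsilyl)oxy]ethyl}dodeca-1,5,11-trien-3-ol | C=C[C@@H](O[Si](CC)(CC)CC)[C@H](CCO[Si](CC)(CC)CC)[C@H](OCc1ccc(OC)cc1)C/C(C)=C/C[C@H](O)C(C)=C | intermediate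
27 | (3S,5E,8R,9S,10R)-9-(2-hydroxyethyl)-8-[(4-methoxybenzyl)oxy]-2,6-dimethyldodeca-1,5,11-triene-3,10-diol | C=C[C@@H](O)[C@H](CCO)[C@H](OCc1ccc(OC)cc1)C/C(C)=C/C[C@H](O)C(C)=C | intermediate
28 | (4R,5R)-5-ethenyl-4-[(1R,3E,6S)-6-hydroxy-1-[(4-methoxybenzyl)oxy]-3,7-dimethylocta-3,7-dien-1-yl]oxolan-2-ol (both anomers) | C=C[C@H]1OC(O)C[C@@H]1[C@H](OCc2ccc(OC)cc2)C/C(C)=C/C[C@H](O)C(C)=C | intermediate
29 | (4R,5R)-5-ethenyl-4-[(1R,3E,6S)-6-hydroxy-1-[(4-methoxybenzyl)oxy]-3,7-dimethylocta-3,7-dien-1-yl]oxolan-2-one | C=C[C@H]1OC(=O)C[C@@H]1[C@H](OCc2ccc(OC)cc2)C/C(C)=C/C[C@H](O)C(C)=C | intermediate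
30 | (4R,5R)-5-ethenyl-4-[(1R,3E,6S)-1-[(4-methoxybenzyl)oxy]-3,7-dimethyl-6-[(triethylsilyl)oxy]octa-3,7-dien-1-yl]oxolan-2-one | C=C[C@H]1OC(=O)C[C@@H]1[C@H](OCc2ccc(OC)cc2)C/C(C)=C/C[C@H](O[Si](CC)(CC)CC)C(C)=C | intermediate
31 | (4R,5R)-5-ethenyl-4-{(1R)-1-[(4-methoxybenzyl)oxy]-2-[(2S,3S)-2-methyl-3-{(2S)-3-methyl-2-[(triethylsilyl)oxy]but-3-en-1-yl}oxiran-2-yl]ethyl}oxolan-2-one | C=C[C@H]1OC(=O)C[C@@H]1[C@H](OCc2ccc(OC)cc2)C[C@]2(C)O[C@H]2C[C@H](O[Si](CC)(CC)CC)C(C)=C | intermediate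
32 | (1S,3S,4Z,6R,7R,8R,10S)-1,10-epoxy-8-[(4-methoxybenzyl)oxy]-3-[(triethylsilyl)oxy]-13-norgermacr-4-en-12,6-olide | C1C(=O)O[C@@H]2/C=C(/C)[C@@H](O[Si](CC)(CC)CC)C[C@@H]3O[C@@]3(C)C[C@@H](OCc4ccc(OC)cc4)[C@@H]12 | intermediate
33 | 13-(dimethylamino)-11,13-dihydro derivative of 35 (both C11 epimers; other centres as in 32) | CN(C)CC1C(=O)O[C@@H]2/C=C(/C)[C@@H](O[Si](CC)(CC)CC)C[C@@H]3O[C@@]3(C)C[C@@H](OCc4ccc(OC)cc4)[C@@H]12 | intermediate
34 | N-methyl quaternary ammonium iodide of 33 | C[N+](C)(C)CC1C(=O)O[C@@H]2/C=C(/C)[C@@H](O[Si](CC)(CC)CC)C[C@@H]3O[C@@]3(C)C[C@@H](OCc4ccc(OC)cc4)[C@@H]12.[I-] | intermediate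
35 | (1S,3S,4Z,6R,7R,8R,10S)-1,10-epoxy-8-[(4-methoxybenzyl)oxy]-3-[(triethylsilyl)oxy]germacra-4,11(13)-dien-12,6-olide | C=C1C(=O)O[C@@H]2/C=C(/C)[C@@H](O[Si](CC)(CC)CC)C[C@@H]3O[C@@]3(C)C[C@@H](OCc4ccc(OC)cc4)[C@@H]12 | intermediate
36 | (1S,3S,4Z,6R,7R,8R,10S)-1,10-epoxy-8-hydroxy-3-[(triethylsilyl)oxy]germacra-4,11(13)-dien-12,6-olide | C=C1C(=O)O[C@@H]2/C=C(/C)[C@@H](O[Si](CC)(CC)CC)C[C@@H]3O[C@@]3(C)C[C@@H](O)[C@@H]12 | intermediate
37 | (1S,3S,4Z,6R,7R,8R,10S)-1,10-epoxy-8-(2-methylpropanoyloxy)-3-[(triethylsilyl)oxy]germacra-4,11(13)-dien-12,6-olide | C=C1C(=O)O[C@@H]2/C=C(/C)[C@@H](O[Si](CC)(CC)CC)C[C@@H]3O[C@@]3(C)C[C@@H](OC(=O)C(C)C)[C@@H]12 | intermediate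
38 | (1S,3S,4Z,6R,7R,8R,10S)-1,10-epoxy-3-hydroxy-8-(2-methylpropanoyloxy)germacra-4,11(13)-dien-12,6-olide (CNP0261225.3) | C=C1C(=O)O[C@@H]2/C=C(/C)[C@@H](O)C[C@@H]3O[C@@]3(C)C[C@@H](OC(=O)C(C)C)[C@@H]12 | target

**Summary**

Total step count: 27. Longest linear sequence: 27 steps (from 1 and 2 to 38).

Three steps most likely to fail:

Step 23, the ring-closing metathesis. The trans-fused lactone and the oxirane may hold the vinyl and isopropenyl groups apart, so that oligomers form instead of the ten-membered ring. The fallback changes the ring order and sets out from alcohol 26, before the lactone exists. Shi epoxidation with the same L-fructose-derived ketone gives the (1S,10S)-epoxy alcohol F3. Ring-closing metathesis of this flexible bis-silyl ether, which has a free allylic hydroxyl next to the 1,1-disubstituted olefin, with the second-generation Hoveyda–Grubbs catalyst (H2IMes)Cl2Ru=CH(2-i-PrOC6H4) gives the ten-membered carbocycle F4. Bu4NF in THF removes both triethylsilyl ethers to give the triol F5. TEMPO/PhI(OAc)2 then oxidises the primary alcohol and closes the γ-lactone onto the existing carbocycle to give the hydroxy lactone F6. Silylation with Et3SiCl and imidazole comes back to the route at 32.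

Step 14, the one-pot carboalumination and alanate opening of ethylene oxide. Transfer of the alkenyl group from the alanate can be slow or can compete with methyl or butyl transfer. The fallback sets out from alkyne 19 and replaces the epoxide opening by a cross-coupling. The same carboalumination is run, but alane 20 is quenched with I2 to give the alkenyl iodide F1. Negishi coupling of F1 with the Reformatsky reagent BrZnCH2CO2Et under zerovalent palladium catalysis (Pd(PPh3)4, THF/DMPU, 50 °C) gives the β,γ-unsaturated ester F2. Reduction of F2 with i-Bu2AlH (CH2Cl2, −78 → 0 °C) comes back to the route at 22.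

Step 24, the enolate Mannich methylenation on the macrocycle. The lactone enolate lies across the ring from the oxirane and could open it transannularly, or deprotonation could be slow. The fallback installs the methylene before the ring is closed and sets out from the acyclic lactone 31. LiN(i-Pr)2 and Eschenmoser's salt give the Mannich base F7, MeI gives the methiodide F8, and NaHCO3 gives the acyclic α-methylene lactone F9. Ring-closing metathesis of F9 with the second-generation Grubbs catalyst, in which the electron-poor exocyclic olefin cannot close a ring with either partner, comes back to the route at 35.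

**Further compounds**

F1 | step 14 | (1E,4R,5R,6R)-1-iodo-4-[(4-methoxybenzyl)oxy]-2-methyl-6-[(triethylsilyl)oxy]-5-{2-[(triethylsilyl)oxy]ethyl}octa-1,7-diene | C=C[C@@H](O[Si](CC)(CC)CC)[C@H](CCO[Si](CC)(CC)CC)[C@H](OCc1ccc(OC)cc1)C/C(C)=C/I
F2 | step 14 | ethyl (3E,6R,7R,8R)-6-[(4-methoxybenzyl)oxy]-4-methyl-8-[(triethylsilyl)oxy]-7-{2-[(triethylsilyl)oxy]ethyl}deca-3,9-dienoate | C=C[C@@H](O[Si](CC)(CC)CC)[C@H](CCO[Si](CC)(CC)CC)[C@H](OCc1ccc(OC)cc1)C/C(C)=C/CC(=O)OCC
F3 | step 23 | (2S)-1-[(2S,3S)-3-{(2R,3R,4R)-2-[(4-methoxybenzyl)oxy]-4-[(triethylsilyl)oxy]-3-{2-[(triethylsilyl)oxy]ethyl}hex-5-en-1-yl}-3-methyloxiran-2-yl]-3-methylbut-3-en-2-ol | C=C[C@@H](O[Si](CC)(CC)CC)[C@H](CCO[Si](CC)(CC)CC)[C@H](OCc1ccc(OC)cc1)C[C@]2(C)O[C@H]2C[C@H](O)C(C)=C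
F4 | step 23 | (1S,3S,4Z,6R,7R,8R,10S)-1,10-epoxy-8-[(4-methoxybenzyl)oxy]-6,12-bis[(triethylsilyl)oxy]-13-norgermacr-4-en-3-ol | CC[Si](CC)(CC)OCC[C@H]1[C@H](O[Si](CC)(CC)CC)/C=C(/C)[C@@H](O)C[C@@H]2O[C@@]2(C)C[C@H]1OCc3ccc(OC)cc3
F5 | step 23 | (1S,3S,4Z,6R,7S,8R,10S)-1,10-epoxy-8-[(4-methoxybenzyl)oxy]-13-norgermacr-4-ene-3,6,12-triol | OCC[C@H]1[C@H](O)/C=C(/C)[C@@H](O)C[C@@H]2O[C@@]2(C)C[C@H]1OCc3ccc(OC)cc3
F6 | step 23 | (1S,3S,4Z,6R,7R,8R,10S)-1,10-epoxy-3-hydroxy-8-[(4-methoxybenzyl)oxy]-13-norgermacr-4-en-12,6-olide | C1C(=O)O[C@@H]2/C=C(/C)[C@@H](O)C[C@@H]3O[C@@]3(C)C[C@@H](OCc4ccc(OC)cc4)[C@@H]12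
F7 | step 24 | 3-[(dimethylamino)methyl] derivative of lactone 31 (both epimers at the lactone α-carbon) | C=C[C@H]1OC(=O)C(CN(C)C)[C@@H]1[C@H](OCc2ccc(OC)cc2)C[C@]2(C)O[C@H]2C[C@H](O[Si](CC)(CC)CC)C(C)=C
F8 | step 24 | N-methyl quaternary ammonium iodide of F7 | C=C[C@H]1OC(=O)C(C[N+](C)(C)C)[C@@H]1[C@H](OCc2ccc(OC)cc2)C[C@]2(C)O[C@H]2C[C@H](O[Si](CC)(CC)CC)C(C)=C.[I-]
F9 | step 24 | (4R,5R)-5-ethenyl-4-{(1R)-1-[(4-methoxybenzyl)oxy]-2-[(2S,3S)-2-methyl-3-{(2S)-3-methyl-2-[(triethylsilyl)oxy]but-3-en-1-yl}oxiran-2-yl]ethyl}-3-methylideneoxolan-2-one | C=C[C@H]1OC(=O)C(=C)[C@@H]1[C@H](OCc2ccc(OC)cc2)C[C@]2(C)O[C@H]2C[C@H](O[Si](CC)(CC)CC)C(C)=C
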